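## Analysis of the target

The target (CNP0321910.1) is a B-type proanthocyanidin trimer carrying three gallate esters: epicatechin 3-O-gallate (upper unit) is bonded from C4 to C8 of epigallocatechin 3-O-gallate (middle unit), which is bonded from its C4 to C8 of catechin 3-O-gallate (lower unit). Each unit is a 2-arylchroman built from a phloroglucinol-type ring A, a pyran ring C and a pendant ring B (catechol in the upper and lower units, pyrogallol in the middle unit). There are eight stereocentres. The upper and middle units are both 2R,3R with the interflavan bond β at C4 (2,3-cis, 3,4-trans); the lower unit is 2R,3S (2,3-trans). The molecule has 22 free phenols (air- and base-sensitive), three esters on hindered secondary alcohols, and two interflavan C4–C8 bonds that ionise under acid. All phenols are therefore carried as benzyl ethers and released by one neutral hydrogenolysis at the end. The main difficulties are forming both interflavan bonds at C8 (not C6) with β configuration at congested positions, and ending with a 2,3-cis, 3,4-trans upper unit. The plan rests on ring C of the upper unit: O1 lies between aromatic C8a and C2. Removing O1 and joining C8a to C2 gives a 3-aryl-4,6-dioxygenated indan-1-one in which C3 is the interflavan carbon C4 and the carbonyl carbon is C2. The C4 stereocentre can thus be set on a carbocycle, and O1 is put in afterwards by oxygen insertion into the aryl–carbonyl bond.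

## Retrosynthetic reasoning

**Target 37 to triol 34.** The 22 benzyl ethers of 36 are removed last, under neutral conditions, because the free polyphenol tolerates no further chemistry. The three ester C–O bonds of 36 are cut next, to triol 34 and acid 35. Late acylation keeps the esters away from organolithiums, amide bases and hydride, and lets one operation serve all three units.

**Triol 34 to lactone 28.** Triol 34 comes from the tris-silyl ether 33. In 33 the C2–H bond of the upper unit is disconnected, leading to hydroxy ketone 31. The forward step is a reductive ring closure through the cyclic oxocarbenium ion 32, and it must deliver hydride anti to the C3 silyloxy group. The C2–aryl bond of 31 is then cut, giving lactone 28 and aryllithium 30 (from bromide 29). The lactone carbonyl thus serves as C2 and ring B arrives as a nucleophile.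

**Lactone 28 to lactone 24.** The C3–O bond is removed via 27 to the unsubstituted lactone 24. Enolate oxidation with 25 should place the oxygen trans to the very large C4 substituent, which is the 3,4-trans relationship required.

**Lactone 24 to indanone 21 (key disconnection).** O1 is excised from 24 to give indanone 21. Forward, peracid 22 has to insert oxygen between the aryl carbon and the carbonyl carbon. Cutting here, and not at C2–C3 or C4–C4a, means the C4 stereocentre is made on a five-membered carbocycle where it is β to the carbonyl and configurationally safe. The aromatic ring A is also bought ready-made.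

**Indanone 21 to aldehyde 17 and ketone 19.** The C3–C3a bond of 21 is cut to the bromochalcone 20. A palladium-catalysed reductive cyclisation with a chiral bisphosphine forms this bond and sets the benzylic stereocentre under catalyst control. Chalcone 20 is cut at its Cα=Cβ bond to aldehyde 17 and methyl ketone 19, which comes from 18 by bromination with 10.

**Aldehyde 17 to monomers 13 and 5.** The formyl carbon of 17 (from 15) replaces the bromine of 14. That bromine served earlier as the cap that keeps C8 of the middle unit from acting as a nucleophile. The interflavan C4–C8 bond of 14 is cut to the C4-activated electrophile 13 and the nucleophile 5. The forward coupling must attack C8 of 5 and the β face of the C4 cation; the cis 2-aryl and 3-silyloxy groups of 13 screen the α face.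

**Monomers to commercial flavan-3-ols.** Compound 13 comes from 11, 9 and 7, and so from (−)-epigallocatechin 6, by benzylation with 2, silylation with 8, bromination with 10 and C4 oxidation in the presence of 12. Compound 5 comes from (+)-catechin 1 by benzylation with 2 and silylation with 4. Six of the eight stereocentres are thereby taken from the chiral pool.

## Alternatives that were turned down

**Alternative 1: ring A of the upper unit from a masked tricarbonyl chain.**
- Disconnection: ring A of the upper unit is opened at C4a–C5 and traced to an open 1,3,5-tricarbonyl chain masked as a 1,3-dioxin-4-one, attached through a silyl enol ether carbon (C4a) to the propargylic carbon C4.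
- Forward key step: heating unmasks an acylketene, C4a acylates at the ketene carbon, and silyl loss with enolisation aromatises the ring. The product is A1, a dimer that carries the 2,4,6-trihydroxyphenyl ring and an arylethynyl group on C4.
- In its favour: the conditions are neutral and thermal, so two gallates can already be in place. The oxygen pattern of ring A is unambiguous, and the alkyne is a latent C2–C3.
- Against it: in the precursor C4 is α to a carbonyl or enol ether and also benzylic and propargylic, so its configuration is at risk. A1 carries three free phenols on an oxidation-prone ring that must then survive semireduction, asymmetric epoxidation and pyran closure. C2 and C3 are still unset, and the tricarbonyl chain costs several C–C bond formations on the dimer.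
- Comparison: this route is stronger in avoiding a peracid on benzyloxy arenes and in avoiding a late triple acylation. The chosen route offers instead a ring A purchased as 18, a C4 centre that is never α to a carbonyl, and fully protected phenols throughout.

**Alternative 2: double cis-epoxide opening.**
- Disconnection: both O1–C2 bonds of the upper and middle units are cut, to an open bis(cis-epoxide) with one free ortho phenol on each ring A.
- Forward key step: a Brønsted or Lewis acid activates both epoxides and each phenol attacks the benzylic epoxide carbon with inversion in a 6-endo opening. The product is A2, with two pyran rings closed and both 3-hydroxyls free.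
- In its favour: two rings and both 2,3-cis relationships arise at once by stereospecific transfer (cis epoxide plus inversion gives 2,3-cis). The design is convergent, and after the key step no organometallic addition or hydride step is needed.
- Against it: the benzylic carbons carry 3,4-bis- and 3,4,5-tris(benzyloxy)phenyl groups and ionise easily, so the opening drifts towards SN1 and inversion is not assured. Both C4 centres must already exist on acyclic chains, and each Z-alkene must be epoxidised with the right facial sense relative to them. Two specific phenols must be kept free among many.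
- Comparison: this route is the more convergent and, after its key step, the shorter. The chosen route offers instead two flavan units taken intact from 1 and 6 with secure C2 and C3 centres, and only one pyran ring to build.

**Alternative 3: benzannulation of the central ring A.**
- Disconnection: ring A of the middle unit is cut across C8–C8a and C6–C7, to a 4-substituted 3-benzyloxycyclobutenone and a siloxyalkyne.
- Forward key step: heating opens the cyclobutenone to a vinylketene, which undergoes [2+2] addition to the ynol ether, a second ring opening and a six-electron closure. The product is the pentasubstituted phenol A3, with C8a–OH as the only free phenol.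
- In its favour: the regiochemistry of the central ring is fixed by construction, so there is no C6/C8 question, and its three oxygens are differentiated. Two large fragments are joined late.
- Against it: both partners are multistep, stereodefined fragments (one carries a complete flavan, the other a propargylic stereocentre, the galloylated lower unit and a second alkyne). A pentasubstituted benzene must form between two bulky groups in a thermal cascade. The stereocentre next to the cyclobutenone passes through ketene intermediates at high temperature. Ring C of the middle unit is still missing after the annulation.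
- Comparison: this route is stronger on C8 regiocontrol. The chosen route answers that with the intrinsic C8 preference of 5 and the bromine cap in 13, and is far shorter because the middle unit 6 needs neither ring A nor ring C construction.

Key step: step 12

## Remarks before the steps

- Abbreviations: Bn = benzyl; TBS = tert-butyldimethylsilyl. "The dimer" means [3-O-TBS-5,7,3',4',5'-penta-O-benzylepigallocatechin]-(4β→8)-[3-O-TBS-5,7,3',4'-tetra-O-benzylcatechin]; "dimer-8-yl" is its radical at C8 of the epigallocatechin (middle) unit.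
- Assumption: the sense of induction of the bisphosphine in step 11 is not predicted here; the (R)-ligand is written, and its antipode is to be used if that is the one that delivers the (3R)-indanone 21.

## Route

Step 1
Reactants: 1 (+)-catechin; 2 benzyl bromide
Product: 3 5,7,3',4'-tetra-O-benzylcatechin (2R,3S)
Conditions: BnBr, K2CO3, DMF, 0 °C to rt, argon
Reagents that add atoms: benzyl bromide, BrCc1ccccc1
Why: Williamson etherification; the four phenols are alkylated under carbonate while the secondary 3-hydroxyl stays free, and no stereocentre is touched.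

Step 2
Reactants: 3 5,7,3',4'-tetra-O-benzylcatechin; 4 tert-butyldimethylsilyl chloride
Product: 5 3-O-TBS-5,7,3',4'-tetra-O-benzylcatechin
Conditions: TBSCl, imidazole, DMF, rt
Reagents that add atoms: tert-butyldimethylsilyl chloride, CC(C)(C)[Si](C)(C)Cl
Why: Silylation of the unhindered equatorial 3-hydroxyl; the TBS ether should survive organolithiums, hydroxide, peracid and cold Lewis acid and falls to fluoride in step 17.

Step 3
Reactants: 6 (−)-epigallocatechin; 2 benzyl bromide
Product: 7 5,7,3',4',5'-penta-O-benzylepigallocatechin (2R,3R)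
Conditions: BnBr, K2CO3, degassed DMF, −10 °C to rt, argon
Reagents that add atoms: benzyl bromide, BrCc1ccccc1
Why: Williamson etherification of the five phenols; cold, oxygen-free conditions keep the pyrogallol ring from autoxidation and C2 from epimerising before the phenols are capped.

Step 4
Reactants: 7 5,7,3',4',5'-penta-O-benzylepigallocatechin; 8 tert-butyldimethylsilyl triflate
Product: 9 3-O-TBS-5,7,3',4',5'-penta-O-benzylepigallocatechin
Conditions: TBSOTf, 2,6-lutidine, CH2Cl2, 0 °C
Reagents that add atoms: tert-butyldimethylsilyl triflate, CC(C)(C)[Si](C)(C)OS(=O)(=O)C(F)(F)F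
Why: The axial 3-hydroxyl of the 2,3-cis series is hindered, so the silyl triflate with a hindered pyridine base is used; silylation before the coupling avoids having to protect this alcohol later, when it is flanked by two aryl groups.

Step 5
Reactants: 9 3-O-TBS-5,7,3',4',5'-penta-O-benzylepigallocatechin; 10 N-bromosuccinimide
Product: 11 8-bromo-3-O-TBS-5,7,3',4',5'-penta-O-benzylepigallocatechin
Conditions: NBS (1.0 equiv), CH2Cl2, −78 to 0 °C
Reagents that add atoms: N-bromosuccinimide, O=C1CCC(=O)N1Br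
Why: Electrophilic aromatic bromination; C8 of ring A is activated by three oxygens and is less hindered than C6 between two benzyloxy groups, so one equivalent at low temperature should give the 8-bromide, which caps C8 in step 7 and is the handle for step 8.

Step 6
Reactants: 11 8-bromo-3-O-TBS-5,7,3',4',5'-penta-O-benzylepigallocatechin; 12 2-ethoxyethanol
Product: 13 8-bromo-4β-(2-ethoxyethoxy)-3-O-TBS-5,7,3',4',5'-penta-O-benzylepigallocatechin
Conditions: DDQ, 2-ethoxyethanol, CH2Cl2, rt
Reagents that add atoms: 2-ethoxyethanol, CCOCCO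
Why: Benzylic oxidation by DDQ; hydride abstraction at C4 gives a quinone-methide-type cation stabilised by ring A, which the alcohol captures anti to the 2-aryl and 3-silyloxy groups. The C4 configuration of 13 is of no consequence because this centre is ionised again in step 7.

Step 7
Reactants: 13 8-bromo-4β-(2-ethoxyethoxy)-3-O-TBS-5,7,3',4',5'-penta-O-benzylepigallocatechin; 5 3-O-TBS-5,7,3',4'-tetra-O-benzylcatechin
Product: 14 8-bromo dimer [8-bromo-3-O-TBS-penta-O-benzylepigallocatechin]-(4β→8)-[3-O-TBS-tetra-O-benzylcatechin]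
Conditions: 5 (3 equiv), TMSOTf (0.5 equiv), CH2Cl2, −78 to −30 °C; then Et3N
Reagents that add atoms: none
Why: Lewis-acid-promoted Friedel–Crafts-type interflavan coupling; the silyl triflate ionises the C4 ether and C8 of 5 (the most nucleophilic and less hindered ring A position) attacks the β face, since the α face is screened by the cis 2-aryl and 3-silyloxy groups, giving the 3,4-trans bond. The bromine keeps the electrophilic unit from reacting as a nucleophile, and the excess of 5, which is recovered, limits further condensation.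

Step 8
Reactants: 14 8-bromo dimer; 15 N,N-dimethylformamide
Product: 17 dimer 8-carbaldehyde (formyl group at C8 of the middle unit), via 8-lithio dimer 16 (not isolated)
Conditions: n-BuLi, THF, −78 °C; DMF, −78 °C to 0 °C; H2O
Reagents that add atoms: N,N-dimethylformamide, CN(C)C=O
Why: Bromine–lithium exchange is fast at −78 °C for an aryl bromide flanked by two oxygens, and the aryllithium is formylated by DMF; benzyl and silyl ethers tolerate these conditions.

Step 9
Reactants: 18 3,5-bis(benzyloxy)acetophenone; 10 N-bromosuccinimide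
Product: 19 2-bromo-3,5-bis(benzyloxy)acetophenone
Conditions: NBS, MeCN, rt
Reagents that add atoms: N-bromosuccinimide, O=C1CCC(=O)N1Br
Why: Electrophilic aromatic bromination; position 2 is ortho to one benzyloxy group and para to the other and is favoured over position 4 between both, and the polar non-acidic medium keeps bromination on the ring and off the methyl ketone.

Step 10
Reactants: 17 dimer 8-carbaldehyde; 19 2-bromo-3,5-bis(benzyloxy)acetophenone
Product: 20 (E)-1-[2-bromo-3,5-bis(benzyloxy)phenyl]-3-(dimer-8-yl)prop-2-en-1-one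
Conditions: KOH, EtOH/THF, rt to 40 °C
Reagents that add atoms: none
Why: Claisen–Schmidt condensation; the aldehyde has no α-hydrogen and the aldol adduct dehydrates to the E-enone. Secondary TBS ethers and benzyl ethers are stable to ethanolic hydroxide at this temperature.

Step 11
Reactants: 20 (E)-1-[2-bromo-3,5-bis(benzyloxy)phenyl]-3-(dimer-8-yl)prop-2-en-1-one
Product: 21 (3R)-4,6-bis(benzyloxy)-3-(dimer-8-yl)indan-1-one
Conditions: Pd(OAc)2 (10 mol %), (R)-3,5-Xyl-MeO-BIPHEP (12 mol %), HCO2Na, DMF, 80 °C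
Reagents that add atoms: none
Why: Intramolecular reductive Heck reaction (hydroarylation) of a 2'-bromochalcone; oxidative addition to zerovalent palladium, carbopalladation that places the aryl carbon on the β-carbon and closes the five-membered ring, then formate reduces the palladium enolate. The bisphosphine on the arylpalladium selects the enone face and sets the new benzylic centre (3R) under catalyst control, the existing stereocentres being remote.

Step 12
Reactants: 21 (3R)-4,6-bis(benzyloxy)-3-(dimer-8-yl)indan-1-one; 22 3-chloroperbenzoic acid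
Product: 24 5,7-bis(benzyloxy)-4-(dimer-8-yl)chroman-2-one (C4 configured as in 21), via peroxyester adduct 23 (not isolated)
Conditions: m-CPBA (3 equiv), NaHCO3, CH2Cl2, 0 °C to rt, dark
Reagents that add atoms: 3-chloroperbenzoic acid, OOC(=O)c1cccc(Cl)c1
Why: The peracid adds to the C1 carbonyl of 21 to give the tetrahedral peroxyester adduct 23. In 23 the C1–C7a bond can lie antiperiplanar to the O–O bond, and the aryl carbon C7a shifts from carbon to oxygen as 3-chlorobenzoate leaves, so that the new oxygen sits between the aryl carbon and the carbonyl carbon (C8a–O1 and O1–C2 in flavan numbering). The closest known reaction type is the Baeyer–Villiger ring expansion of indan-1-ones to 3,4-dihydrocoumarins. The six-membered lactone arises by this 1,2-shift, which enlarges the five-membered ring by one atom; no ring-closing attack takes place. No stereocentre is created, and the benzylic centre C3 of 21 is β to the carbonyl, takes no part and becomes C4 of 24 unchanged. Two selectivities are needed: migration of the aryl carbon in preference to the methylene carbon, and reaction of the peracid at the ketone only. The first rests on π-participation of the arene in the shift against an unbranched primary carbon, as in indan-1-one itself; the second on the absence of alkenes, amines or sulfides and on the NaHCO3 buffer, which keeps strong acid out so that ring hydroxylation of the benzyloxy arenes, silyl ether loss and interflavan ionisation are held back.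

Step 13
Reactants: 24 5,7-bis(benzyloxy)-4-(dimer-8-yl)chroman-2-one; 25 2-(phenylsulfonyl)-3-phenyloxaziridine (racemic)
Product: 27 (3R)-3-hydroxy-5,7-bis(benzyloxy)-4-(dimer-8-yl)chroman-2-one (3,4-trans), via potassium enolate 26 (not isolated)
Conditions: KN(SiMe3)2, THF, −78 °C; 25, −78 °C; AcOH, −78 °C
Reagents that add atoms: 2-(phenylsulfonyl)-3-phenyloxaziridine, O=S(=O)(N1OC1c1ccccc1)c1ccccc1
Why: Enolate hydroxylation with an N-sulfonyloxaziridine; the oxidant approaches the enolate face opposite the very large C4 aryl group, so the new C3–O bond is trans to it. The potassium counter-ion and −78 °C limit addition to the sulfonylimine by-product and ketene-type opening of the aryl ester enolate.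

Step 14
Reactants: 27 (3R)-3-hydroxy-5,7-bis(benzyloxy)-4-(dimer-8-yl)chroman-2-one; 8 tert-butyldimethylsilyl triflate
Product: 28 (3R)-3-(tert-butyldimethylsilyloxy)-5,7-bis(benzyloxy)-4-(dimer-8-yl)chroman-2-one (3,4-trans)
Conditions: TBSOTf, 2,6-lutidine, CH2Cl2, −20 to 0 °C
Reagents that add atoms: tert-butyldimethylsilyl triflate, CC(C)(C)[Si](C)(C)OS(=O)(=O)C(F)(F)F
Why: Silylation of the α-hydroxy lactone so that no alkoxide is present in step 15; the same silyl group as on the other two units allows one deprotection in step 17.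

Step 15
Reactants: 28 (3R)-3-(tert-butyldimethylsilyloxy)-5,7-bis(benzyloxy)-4-(dimer-8-yl)chroman-2-one; 29 4-bromo-1,2-bis(benzyloxy)benzene
Product: 31 hydroxy ketone 1-[3,4-bis(benzyloxy)phenyl]-2-(tert-butyldimethylsilyloxy)-3-[2-hydroxy-4,6-bis(benzyloxy)phenyl]-3-(dimer-8-yl)propan-1-one (C2 and C3 of the chain as C3 and C4 of 28), via 3,4-bis(benzyloxy)phenyllithium 30 (not isolated)
Conditions: 29, n-BuLi, THF, −78 °C; then 28 (0.8 equiv relative to 30), −78 °C; AcOH, −78 °C
Reagents that add atoms: 4-bromo-1,2-bis(benzyloxy)benzene, Brc1ccc(OCc2ccccc2)c(OCc2ccccc2)c1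
Why: Bromine–lithium exchange gives the aryllithium, which adds once to the aryl lactone carbonyl; the tetrahedral adduct opens to the lithium phenoxide and an aryl ketone. That ketone is deactivated by its electron-rich aryl group, the neighbouring silyloxy group and the crowded C3, so a small excess at −78 °C with a cold acid quench should stop at 31 with C3 intact.

Step 16
Reactants: 31 hydroxy ketone
Product: 33 tris-O-TBS perbenzyl trimer [3-O-TBS-tetra-O-benzylepicatechin]-(4β→8)-[3-O-TBS-penta-O-benzylepigallocatechin]-(4β→8)-[3-O-TBS-tetra-O-benzylcatechin], via oxocarbenium ion 32 (not isolated)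
Conditions: Et3SiH (10 equiv), BF3·OEt2 (2 equiv), CH2Cl2, −78 to −40 °C; then Et3N
Reagents that add atoms: none
Why: Reductive cyclisation (ionic hydrogenation): the Lewis acid brings the phenol onto the ketone and removes water to give the 2-aryl oxocarbenium ion 32, which the silane reduces. In the half-chair of 32 the C4 aryl and C3 silyloxy groups should both be pseudoaxial (avoiding the 5-benzyloxy group and the 2-aryl group respectively), and hydride adds axially anti to the neighbouring silyloxy group, which gives the 2,3-cis flavan; C3 and C4 are not touched.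

Step 17
Reactants: 33 tris-O-TBS perbenzyl trimer
Product: 34 perbenzyl trimer triol [tetra-O-benzylepicatechin]-(4β→8)-[penta-O-benzylepigallocatechin]-(4β→8)-[tetra-O-benzylcatechin]
Conditions: Bu4NF, THF, rt to 45 °C
Reagents that add atoms: none
Why: Fluoride cleaves the three Si–O bonds; benzyl ethers, the chroman rings and the interflavan bonds are inert to these conditions, and warming is allowed for the hindered axial silyl ethers.

Step 18
Reactants: 34 perbenzyl trimer triol; 35 3,4,5-tris(benzyloxy)benzoic acid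
Product: 36 perbenzylated tris-gallate (3,4,5-tri-O-benzylgalloyl ester at O3 of each unit of 34)
Conditions: 35 (6 equiv), DCC, DMAP, CH2Cl2, rt to 40 °C
Reagents that add atoms: 3,4,5-tris(benzyloxy)benzoic acid, OC(=O)c1cc(OCc2ccccc2)c(OCc2ccccc2)c(OCc2ccccc2)c1
Why: Steglich esterification; acyl transfer through the acylpyridinium reaches the hindered secondary hydroxyls, and the excess of acid with gentle warming is meant to drive all three to completion without touching a stereocentre.

Step 19
Reactants: 36 perbenzylated tris-gallate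
Product: 37 epicatechin-3-O-gallate-(4β→8)-epigallocatechin-3-O-gallate-(4β→8)-catechin-3-O-gallate (target)
Conditions: H2 (1 atm), Pd(OH)2 on carbon, THF/MeOH/H2O, rt
Reagents that add atoms: none
Why: Hydrogenolysis of the 22 benzyl ethers under neutral conditions; the gallate esters, the interflavan bonds and all eight stereocentres are not affected.

## Compound list

1 | (+)-catechin | Oc1cc(O)c2c(c1)O[C@H](c1ccc(O)c(O)c1)[C@@H](O)C2 | starting material
2 | benzyl bromide | BrCc1ccccc1 | starting material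
3 | 5,7,3',4'-tetra-O-benzylcatechin | c1c(OCc5ccccc5)cc(OCc5ccccc5)c2c1O[C@H](c1ccc(OCc5ccccc5)c(OCc5ccccc5)c1)[C@@H](O)C2 | intermediate
4 | tert-butyldimethylsilyl chloride | CC(C)(C)[Si](C)(C)Cl | starting material
5 | 3-O-TBS-5,7,3',4'-tetra-O-benzylcatechin | c1c(OCc5ccccc5)cc(OCc5ccccc5)c2c1O[C@H](c1ccc(OCc5ccccc5)c(OCc5ccccc5)c1)[C@@H](O[Si](C)(C)C(C)(C)C)C2 | intermediate
6 | (−)-epigallocatechin | O[C@@H]1Cc2c(O)cc(O)cc2O[C@@H]1c1cc(O)c(O)c(O)c1 | starting material
7 | 5,7,3',4',5'-penta-O-benzylepigallocatechin | O[C@@H]1Cc2c(OCc5ccccc5)cc(OCc5ccccc5)cc2O[C@@H]1c1cc(OCc5ccccc5)c(OCc5ccccc5)c(OCc5ccccc5)c1 | intermediate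
8 | tert-butyldimethylsilyl triflate | CC(C)(C)[Si](C)(C)OS(=O)(=O)C(F)(F)F | starting material
9 | 3-O-TBS-5,7,3',4',5'-penta-O-benzylepigallocatechin | CC(C)(C)[Si](C)(C)O[C@@H]1Cc2c(OCc5ccccc5)cc(OCc5ccccc5)cc2O[C@@H]1c1cc(OCc5ccccc5)c(OCc5ccccc5)c(OCc5ccccc5)c1 | intermediate
10 | N-bromosuccinimide | O=C1CCC(=O)N1Br | starting material
11 | 8-bromo-3-O-TBS-5,7,3',4',5'-penta-O-benzylepigallocatechin | CC(C)(C)[Si](C)(C)O[C@@H]1Cc2c(OCc5ccccc5)cc(OCc5ccccc5)c(Br)c2O[C@@H]1c1cc(OCc5ccccc5)c(OCc5ccccc5)c(OCc5ccccc5)c1 | intermediate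
12 | 2-ethoxyethanol | CCOCCO | starting material
13 | 8-bromo-4β-(2-ethoxyethoxy)-3-O-TBS-5,7,3',4',5'-penta-O-benzylepigallocatechin | CC(C)(C)[Si](C)(C)O[C@@H]1[C@@H](OCCOCC)c2c(OCc5ccccc5)cc(OCc5ccccc5)c(Br)c2O[C@@H]1c1cc(OCc5ccccc5)c(OCc5ccccc5)c(OCc5ccccc5)c1 | intermediate
14 | 8-bromo dimer, [8-bromo-3-O-TBS-penta-O-benzylepigallocatechin]-(4β→8)-[3-O-TBS-tetra-O-benzylcatechin] | CC(C)(C)[Si](C)(C)O[C@@H]1[C@@H](c2c(OCc5ccccc5)cc(OCc5ccccc5)c3c2O[C@H](c2ccc(OCc5ccccc5)c(OCc5ccccc5)c2)[C@@H](O[Si](C)(C)C(C)(C)C)C3)c2c(OCc5ccccc5)cc(OCc5ccccc5)c(Br)c2O[C@@H]1c1cc(OCc5ccccc5)c(OCc5ccccc5)c(OCc5ccccc5)c1 | intermediate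
15 | N,N-dimethylformamide | CN(C)C=O | starting material
16 | 8-lithio dimer | CC(C)(C)[Si](C)(C)O[C@@H]1[C@@H](c2c(OCc5ccccc5)cc(OCc5ccccc5)c3c2O[C@H](c2ccc(OCc5ccccc5)c(OCc5ccccc5)c2)[C@@H](O[Si](C)(C)C(C)(C)C)C3)c2c(OCc5ccccc5)cc(OCc5ccccc5)c([Li])c2O[C@@H]1c1cc(OCc5ccccc5)c(OCc5ccccc5)c(OCc5ccccc5)c1 | intermediate
17 | dimer 8-carbaldehyde | CC(C)(C)[Si](C)(C)O[C@@H]1[C@@H](c2c(OCc5ccccc5)cc(OCc5ccccc5)c3c2O[C@H](c2ccc(OCc5ccccc5)c(OCc5ccccc5)c2)[C@@H](O[Si](C)(C)C(C)(C)C)C3)c2c(OCc5ccccc5)cc(OCc5ccccc5)c(C=O)c2O[C@@H]1c1cc(OCc5ccccc5)c(OCc5ccccc5)c(OCc5ccccc5)c1 | intermediate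
18 | 3,5-bis(benzyloxy)acetophenone | CC(=O)c1cc(OCc2ccccc2)cc(OCc2ccccc2)c1 | starting material
19 | 2-bromo-3,5-bis(benzyloxy)acetophenone | CC(=O)c1cc(OCc2ccccc2)cc(OCc2ccccc2)c1Br | intermediate
20 | (E)-1-[2-bromo-3,5-bis(benzyloxy)phenyl]-3-(dimer-8-yl)prop-2-en-1-one | CC(C)(C)[Si](C)(C)O[C@@H]1[C@@H](c2c(OCc5ccccc5)cc(OCc5ccccc5)c3c2O[C@H](c2ccc(OCc5ccccc5)c(OCc5ccccc5)c2)[C@@H](O[Si](C)(C)C(C)(C)C)C3)c2c(OCc5ccccc5)cc(OCc5ccccc5)c(/C=C/C(=O)c3cc(OCc5ccccc5)cc(OCc5ccccc5)c3Br)c2O[C@@H]1c1cc(OCc5ccccc5)c(OCc5ccccc5)c(OCc5ccccc5)c1 | intermediate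
21 | (3R)-4,6-bis(benzyloxy)-3-(dimer-8-yl)indan-1-one | CC(C)(C)[Si](C)(C)O[C@@H]1[C@@H](c2c(OCc5ccccc5)cc(OCc5ccccc5)c3c2O[C@H](c2ccc(OCc5ccccc5)c(OCc5ccccc5)c2)[C@@H](O[Si](C)(C)C(C)(C)C)C3)c2c(OCc5ccccc5)cc(OCc5ccccc5)c([C@@H]3CC(=O)c4cc(OCc5ccccc5)cc(OCc5ccccc5)c43)c2O[C@@H]1c1cc(OCc5ccccc5)c(OCc5ccccc5)c(OCc5ccccc5)c1 | intermediate
22 | 3-chloroperbenzoic acid | OOC(=O)c1cccc(Cl)c1 | starting material
23 | peroxyester adduct of 21 (1-hydroxy-1-(3-chlorobenzoylperoxy)indane, either configuration at C1) | CC(C)(C)[Si](C)(C)O[C@@H]1[C@@H](c2c(OCc5ccccc5)cc(OCc5ccccc5)c3c2O[C@H](c2ccc(OCc5ccccc5)c(OCc5ccccc5)c2)[C@@H](O[Si](C)(C)C(C)(C)C)C3)c2c(OCc5ccccc5)cc(OCc5ccccc5)c([C@@H]3CC(O)(OOC(=O)c4cccc(Cl)c4)c4cc(OCc5ccccc5)cc(OCc5ccccc5)c43)c2O[C@@H]1c1cc(OCc5ccccc5)c(OCc5ccccc5)c(OCc5ccccc5)c1 | intermediate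
24 | 5,7-bis(benzyloxy)-4-(dimer-8-yl)chroman-2-one, C4 as the 4β interflavan carbon of the upper unit | CC(C)(C)[Si](C)(C)O[C@@H]1[C@@H](c2c(OCc5ccccc5)cc(OCc5ccccc5)c3c2O[C@H](c2ccc(OCc5ccccc5)c(OCc5ccccc5)c2)[C@@H](O[Si](C)(C)C(C)(C)C)C3)c2c(OCc5ccccc5)cc(OCc5ccccc5)c([C@@H]3CC(=O)Oc4cc(OCc5ccccc5)cc(OCc5ccccc5)c43)c2O[C@@H]1c1cc(OCc5ccccc5)c(OCc5ccccc5)c(OCc5ccccc5)c1 | intermediate
25 | 2-(phenylsulfonyl)-3-phenyloxaziridine (racemic) | O=S(=O)(N1OC1c1ccccc1)c1ccccc1 | starting material
26 | potassium enolate of 24 | CC(C)(C)[Si](C)(C)O[C@@H]1[C@@H](c2c(OCc5ccccc5)cc(OCc5ccccc5)c3c2O[C@H](c2ccc(OCc5ccccc5)c(OCc5ccccc5)c2)[C@@H](O[Si](C)(C)C(C)(C)C)C3)c2c(OCc5ccccc5)cc(OCc5ccccc5)c([C@@H]3C=C([O-])Oc4cc(OCc5ccccc5)cc(OCc5ccccc5)c43)c2O[C@@H]1c1cc(OCc5ccccc5)c(OCc5ccccc5)c(OCc5ccccc5)c1.[K+] | intermediate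
27 | (3R)-3-hydroxy-5,7-bis(benzyloxy)-4-(dimer-8-yl)chroman-2-one, 3,4-trans | CC(C)(C)[Si](C)(C)O[C@@H]1[C@@H](c2c(OCc5ccccc5)cc(OCc5ccccc5)c3c2O[C@H](c2ccc(OCc5ccccc5)c(OCc5ccccc5)c2)[C@@H](O[Si](C)(C)C(C)(C)C)C3)c2c(OCc5ccccc5)cc(OCc5ccccc5)c([C@H]3c4c(OCc5ccccc5)cc(OCc5ccccc5)cc4OC(=O)[C@@H]3O)c2O[C@@H]1c1cc(OCc5ccccc5)c(OCc5ccccc5)c(OCc5ccccc5)c1 | intermediate
28 | (3R)-3-(tert-butyldimethylsilyloxy)-5,7-bis(benzyloxy)-4-(dimer-8-yl)chroman-2-one, 3,4-trans | CC(C)(C)[Si](C)(C)O[C@@H]1[C@@H](c2c(OCc5ccccc5)cc(OCc5ccccc5)c3c2O[C@H](c2ccc(OCc5ccccc5)c(OCc5ccccc5)c2)[C@@H](O[Si](C)(C)C(C)(C)C)C3)c2c(OCc5ccccc5)cc(OCc5ccccc5)c([C@H]3c4c(OCc5ccccc5)cc(OCc5ccccc5)cc4OC(=O)[C@@H]3O[Si](C)(C)C(C)(C)C)c2O[C@@H]1c1cc(OCc5ccccc5)c(OCc5ccccc5)c(OCc5ccccc5)c1 | intermediate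
29 | 4-bromo-1,2-bis(benzyloxy)benzene | Brc1ccc(OCc2ccccc2)c(OCc2ccccc2)c1 | starting material
30 | 3,4-bis(benzyloxy)phenyllithium | [Li]c1ccc(OCc2ccccc2)c(OCc2ccccc2)c1 | intermediate
31 | hydroxy ketone, 1-[3,4-bis(benzyloxy)phenyl]-2-(tert-butyldimethylsilyloxy)-3-[2-hydroxy-4,6-bis(benzyloxy)phenyl]-3-(dimer-8-yl)propan-1-one | CC(C)(C)[Si](C)(C)O[C@@H]1[C@@H](c2c(OCc5ccccc5)cc(OCc5ccccc5)c3c2O[C@H](c2ccc(OCc5ccccc5)c(OCc5ccccc5)c2)[C@@H](O[Si](C)(C)C(C)(C)C)C3)c2c(OCc5ccccc5)cc(OCc5ccccc5)c([C@@H](c3c(OCc5ccccc5)cc(OCc5ccccc5)cc3O)[C@@H](O[Si](C)(C)C(C)(C)C)C(=O)c3ccc(OCc5ccccc5)c(OCc5ccccc5)c3)c2O[C@@H]1c1cc(OCc5ccccc5)c(OCc5ccccc5)c(OCc5ccccc5)c1 | intermediate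
32 | oxocarbenium ion (2-aryl-3-silyloxy-4-(dimer-8-yl)-3,4-dihydrochromenylium) | CC(C)(C)[Si](C)(C)O[C@@H]1[C@@H](c2c(OCc5ccccc5)cc(OCc5ccccc5)c3c2O[C@H](c2ccc(OCc5ccccc5)c(OCc5ccccc5)c2)[C@@H](O[Si](C)(C)C(C)(C)C)C3)c2c(OCc5ccccc5)cc(OCc5ccccc5)c([C@H]3c4c(OCc5ccccc5)cc(OCc5ccccc5)cc4[O+]=C(c4ccc(OCc5ccccc5)c(OCc5ccccc5)c4)[C@@H]3O[Si](C)(C)C(C)(C)C)c2O[C@@H]1c1cc(OCc5ccccc5)c(OCc5ccccc5)c(OCc5ccccc5)c1 | intermediate
33 | tris-O-TBS perbenzyl trimer | CC(C)(C)[Si](C)(C)O[C@@H]1[C@@H](c2c(OCc5ccccc5)cc(OCc5ccccc5)c3c2O[C@H](c2ccc(OCc5ccccc5)c(OCc5ccccc5)c2)[C@@H](O[Si](C)(C)C(C)(C)C)C3)c2c(OCc5ccccc5)cc(OCc5ccccc5)c([C@H]3c4c(OCc5ccccc5)cc(OCc5ccccc5)cc4O[C@H](c4ccc(OCc5ccccc5)c(OCc5ccccc5)c4)[C@@H]3O[Si](C)(C)C(C)(C)C)c2O[C@@H]1c1cc(OCc5ccccc5)c(OCc5ccccc5)c(OCc5ccccc5)c1 | intermediate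
34 | perbenzyl trimer triol | O[C@@H]1[C@@H](c2c(OCc5ccccc5)cc(OCc5ccccc5)c3c2O[C@H](c2ccc(OCc5ccccc5)c(OCc5ccccc5)c2)[C@@H](O)C3)c2c(OCc5ccccc5)cc(OCc5ccccc5)c([C@H]3c4c(OCc5ccccc5)cc(OCc5ccccc5)cc4O[C@H](c4ccc(OCc5ccccc5)c(OCc5ccccc5)c4)[C@@H]3O)c2O[C@@H]1c1cc(OCc5ccccc5)c(OCc5ccccc5)c(OCc5ccccc5)c1 | intermediate
35 | 3,4,5-tris(benzyloxy)benzoic acid | OC(=O)c1cc(OCc2ccccc2)c(OCc2ccccc2)c(OCc2ccccc2)c1 | starting material
36 | perbenzylated tris-gallate | O=C(O[C@@H]1[C@@H](c2c(OCc5ccccc5)cc(OCc5ccccc5)c3c2O[C@H](c2ccc(OCc5ccccc5)c(OCc5ccccc5)c2)[C@@H](OC(=O)c2cc(OCc5ccccc5)c(OCc5ccccc5)c(OCc5ccccc5)c2)C3)c2c(OCc5ccccc5)cc(OCc5ccccc5)c([C@H]3c4c(OCc5ccccc5)cc(OCc5ccccc5)cc4O[C@H](c4ccc(OCc5ccccc5)c(OCc5ccccc5)c4)[C@@H]3OC(=O)c3cc(OCc5ccccc5)c(OCc5ccccc5)c(OCc5ccccc5)c3)c2O[C@@H]1c1cc(OCc5ccccc5)c(OCc5ccccc5)c(OCc5ccccc5)c1)c1cc(OCc5ccccc5)c(OCc5ccccc5)c(OCc5ccccc5)c1 | intermediate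
37 | epicatechin-3-O-gallate-(4β→8)-epigallocatechin-3-O-gallate-(4β→8)-catechin-3-O-gallate | O=C(O[C@@H]1[C@@H](c2c(O)cc(O)c3c2O[C@H](c2ccc(O)c(O)c2)[C@@H](OC(=O)c2cc(O)c(O)c(O)c2)C3)c2c(O)cc(O)c([C@H]3c4c(O)cc(O)cc4O[C@H](c4ccc(O)c(O)c4)[C@@H]3OC(=O)c3cc(O)c(O)c(O)c3)c2O[C@@H]1c1cc(O)c(O)c(O)c1)c1cc(O)c(O)c(O)c1 | target

## Step count and weak points

Total step count: 19. Longest linear sequence: 16 steps, from (−)-epigallocatechin 6 (steps 3 to 8 and 10 to 19).

**Step 12 (key step).**
- What may go wrong: migration of the methylene carbon in place of the aryl carbon, because both benzyloxy groups are meta to the migrating carbon and give it no resonance support. Addition of the peracid to a conjugated, crowded ketone may also be slow, which gives time for electrophilic hydroxylation of the free C6 positions of the phloroglucinol-type rings.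
- Fallback (sets out from 14, returns at 24): the oxygen is brought in with ring A and not inserted. Bromine–lithium exchange on 14 (n-BuLi, THF, −78 °C) and a quench with 2-isopropoxy-4,4,5,5-tetramethyl-1,3,2-dioxaborolane would give the dimer 8-pinacolboronate F1. 5,7-Bis(benzyloxy)coumarin F2 would be made from 5,7-dihydroxycoumarin (BnBr, K2CO3, DMF). Rhodium-catalysed asymmetric 1,4-addition of F1 to F2 (Rh(acac)(C2H4)2, SEGPHOS of the appropriate handedness, KOH, dioxane/H2O, 60 °C), the known conjugate arylation of coumarins, would give 24 directly. Its own weakness is protodeboronation of a di-ortho-oxygenated arylboron reagent.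

**Step 11.**
- What may go wrong: carbopalladation at a β-carbon that carries a di-ortho-substituted aryl group may be slow, so that formate reduces the arylpalladium first and the bromine is lost without ring closure. Facial discrimination by the ligand may also be weak at 80 °C on so large a substrate.
- Fallback (sets out from 20, returns at 21): the stereocentre is set by hydride delivery and not by the C–C bond formation. Cyclisation of 20 with an achiral catalyst (Pd(OAc)2, PPh3, HCO2Na, DMF) would give 21 together with its (3S)-epimer F3. The mixture would be converted into the trimethylsilyl enol ethers F4 (LiN(SiMe3)2, Me3SiCl, THF, −78 °C) and dehydrogenated by Saegusa–Ito oxidation (Pd(OAc)2, MeCN) to the 3-(dimer-8-yl)inden-1-one F5. Copper hydride conjugate reduction (Cu(OAc)2, DTBM-SEGPHOS of the appropriate handedness, polymethylhydrosiloxane, t-BuOH, toluene, 0 °C) would then return 21.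

**Step 15.**
- What may go wrong: a second addition of the aryllithium to the ketone that is released when the tetrahedral adduct expels the phenoxide, or enolisation at C3 with loss of configuration.
- Fallback (sets out from 28, returns at 31): the lactone would be opened with N,O-dimethylhydroxylamine hydrochloride and i-PrMgCl (THF, −20 °C) to the phenolic N-methoxy-N-methylamide F6. Treatment with 30 (2.5 equiv, THF, −78 °C; the first equivalent deprotonates the phenol) would give 31 through a chelated adduct that cannot add a second aryl group.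

**Step 16.**
- What may go wrong: hydride delivery to the other face of 32, since the required β face is syn to the pseudoaxial C4 aryl group; this would give the 2,3-trans epimer. Reversible deprotonation of 32 at C3, or acid ionisation of an interflavan bond, are further risks.
- Fallback (sets out from 28, returns at 33): the order of the two nucleophiles is reversed, so that a face preferred for steric reasons now places the aryl group, not the hydrogen, anti to the C4 substituent. Reduction of 28 with i-Bu2AlH (CH2Cl2, −78 °C) would give the lactol F7. Potassium [3,4-bis(benzyloxy)phenyl]trifluoroborate F8 would be made from 30 (B(OMe)3, then KHF2). BF3·OEt2-promoted addition of F8 to the oxocarbenium ion derived from F7 (CH2Cl2/MeCN, −40 to 0 °C) would give 33.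

## Further compounds

F1 | step 12 | dimer 8-(4,4,5,5-tetramethyl-1,3,2-dioxaborolan-2-yl) derivative | CC(C)(C)[Si](C)(C)O[C@@H]1[C@@H](c2c(OCc5ccccc5)cc(OCc5ccccc5)c3c2O[C@H](c2ccc(OCc5ccccc5)c(OCc5ccccc5)c2)[C@@H](O[Si](C)(C)C(C)(C)C)C3)c2c(OCc5ccccc5)cc(OCc5ccccc5)c(B3OC(C)(C)C(C)(C)O3)c2O[C@@H]1c1cc(OCc5ccccc5)c(OCc5ccccc5)c(OCc5ccccc5)c1
F2 | step 12 | 5,7-bis(benzyloxy)coumarin | O=c1ccc2c(OCc3ccccc3)cc(OCc3ccccc3)cc2o1
F3 | step 11 | (3S)-4,6-bis(benzyloxy)-3-(dimer-8-yl)indan-1-one | CC(C)(C)[Si](C)(C)O[C@@H]1[C@@H](c2c(OCc5ccccc5)cc(OCc5ccccc5)c3c2O[C@H](c2ccc(OCc5ccccc5)c(OCc5ccccc5)c2)[C@@H](O[Si](C)(C)C(C)(C)C)C3)c2c(OCc5ccccc5)cc(OCc5ccccc5)c([C@H]3CC(=O)c4cc(OCc5ccccc5)cc(OCc5ccccc5)c43)c2O[C@@H]1c1cc(OCc5ccccc5)c(OCc5ccccc5)c(OCc5ccccc5)c1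
F4 | step 11 | 4,6-bis(benzyloxy)-1-(dimer-8-yl)-3-(trimethylsilyloxy)-1H-indene, both configurations at C1 | CC(C)(C)[Si](C)(C)O[C@@H]1[C@@H](c2c(OCc5ccccc5)cc(OCc5ccccc5)c3c2O[C@H](c2ccc(OCc5ccccc5)c(OCc5ccccc5)c2)[C@@H](O[Si](C)(C)C(C)(C)C)C3)c2c(OCc5ccccc5)cc(OCc5ccccc5)c(C3C=C(O[Si](C)(C)C)c4cc(OCc5ccccc5)cc(OCc5ccccc5)c43)c2O[C@@H]1c1cc(OCc5ccccc5)c(OCc5ccccc5)c(OCc5ccccc5)c1
F5 | step 11 | 4,6-bis(benzyloxy)-3-(dimer-8-yl)inden-1-one | CC(C)(C)[Si](C)(C)O[C@@H]1[C@@H](c2c(OCc5ccccc5)cc(OCc5ccccc5)c3c2O[C@H](c2ccc(OCc5ccccc5)c(OCc5ccccc5)c2)[C@@H](O[Si](C)(C)C(C)(C)C)C3)c2c(OCc5ccccc5)cc(OCc5ccccc5)c(C3=CC(=O)c4cc(OCc5ccccc5)cc(OCc5ccccc5)c43)c2O[C@@H]1c1cc(OCc5ccccc5)c(OCc5ccccc5)c(OCc5ccccc5)c1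
F6 | step 15 | N-methoxy-N-methyl-2-(tert-butyldimethylsilyloxy)-3-[2-hydroxy-4,6-bis(benzyloxy)phenyl]-3-(dimer-8-yl)propanamide | CC(C)(C)[Si](C)(C)O[C@@H]1[C@@H](c2c(OCc5ccccc5)cc(OCc5ccccc5)c3c2O[C@H](c2ccc(OCc5ccccc5)c(OCc5ccccc5)c2)[C@@H](O[Si](C)(C)C(C)(C)C)C3)c2c(OCc5ccccc5)cc(OCc5ccccc5)c([C@@H](c3c(OCc5ccccc5)cc(OCc5ccccc5)cc3O)[C@@H](O[Si](C)(C)C(C)(C)C)C(=O)N(C)OC)c2O[C@@H]1c1cc(OCc5ccccc5)c(OCc5ccccc5)c(OCc5ccccc5)c1
F7 | step 16 | 3-(tert-butyldimethylsilyloxy)-5,7-bis(benzyloxy)-4-(dimer-8-yl)chroman-2-ol, both anomers | CC(C)(C)[Si](C)(C)O[C@@H]1[C@@H](c2c(OCc5ccccc5)cc(OCc5ccccc5)c3c2O[C@H](c2ccc(OCc5ccccc5)c(OCc5ccccc5)c2)[C@@H](O[Si](C)(C)C(C)(C)C)C3)c2c(OCc5ccccc5)cc(OCc5ccccc5)c([C@H]3c4c(OCc5ccccc5)cc(OCc5ccccc5)cc4OC(O)[C@@H]3O[Si](C)(C)C(C)(C)C)c2O[C@@H]1c1cc(OCc5ccccc5)c(OCc5ccccc5)c(OCc5ccccc5)c1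
F8 | step 16 | potassium [3,4-bis(benzyloxy)phenyl]trifluoroborate | [K+].F[B-](F)(F)c1ccc(OCc2ccccc2)c(OCc2ccccc2)c1
A1 | alternative 1 | benzylated bis-gallate dimer with the 2,4,6-trihydroxyphenyl ring A of the upper unit and a 3,4-bis(benzyloxy)phenylethynyl group on the propargylic C4 | O=C(O[C@@H]1[C@@H](c2c(OCc5ccccc5)cc(OCc5ccccc5)c3c2O[C@H](c2ccc(OCc5ccccc5)c(OCc5ccccc5)c2)[C@@H](OC(=O)c2cc(OCc5ccccc5)c(OCc5ccccc5)c(OCc5ccccc5)c2)C3)c2c(OCc5ccccc5)cc(OCc5ccccc5)c([C@H](C#Cc4ccc(OCc5ccccc5)c(OCc5ccccc5)c4)c4c(O)cc(O)cc4O)c2O[C@@H]1c1cc(OCc5ccccc5)c(OCc5ccccc5)c(OCc5ccccc5)c1)c1cc(OCc5ccccc5)c(OCc5ccccc5)c(OCc5ccccc5)c1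
A2 | alternative 2 | benzylated trimer with free 3-hydroxyls on the upper and middle units and the tri-O-benzylgallate on the lower unit | O[C@@H]1[C@@H](c2c(OCc5ccccc5)cc(OCc5ccccc5)c3c2O[C@H](c2ccc(OCc5ccccc5)c(OCc5ccccc5)c2)[C@@H](OC(=O)c2cc(OCc5ccccc5)c(OCc5ccccc5)c(OCc5ccccc5)c2)C3)c2c(OCc5ccccc5)cc(OCc5ccccc5)c([C@H]3c4c(OCc5ccccc5)cc(OCc5ccccc5)cc4O[C@H](c4ccc(OCc5ccccc5)c(OCc5ccccc5)c4)[C@@H]3O)c2O[C@@H]1c1cc(OCc5ccccc5)c(OCc5ccccc5)c(OCc5ccccc5)c1
A3 | alternative 3 | pentasubstituted phenol (ring A of the middle unit) joining the silylated upper flavan at C8 and the propargylic C4 with the galloylated lower unit at C4a | Oc1c([C@H]3c4c(OCc5ccccc5)cc(OCc5ccccc5)cc4O[C@H](c4ccc(OCc5ccccc5)c(OCc5ccccc5)c4)[C@@H]3O[Si](C)(C)C(C)(C)C)c(O[Si](C(C)C)(C(C)C)C(C)C)cc(OCc5ccccc5)c1[C@H](c2c(OCc5ccccc5)cc(OCc5ccccc5)c3c2O[C@H](c2ccc(OCc5ccccc5)c(OCc5ccccc5)c2)[C@@H](OC(=O)c2cc(OCc5ccccc5)c(OCc5ccccc5)c(OCc5ccccc5)c2)C3)C#Cc6cc(OCc5ccccc5)c(OCc5ccccc5)c(OCc5ccccc5)c6
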